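**Plan** (ring numbering used throughout: C1 carries the CH2OAc carbon C7, C2 is the ring =CH, C3 the adjacent CH2, C4 the ring stereocentre)
1. Retrosynthetic cuts, in order: the two acetates; the E-CH=CH bond of the side chain (cross-metathesis); the ring bond C2–C3 (intramolecular alkylation of a lithiated allyl sulfoxide, then [2,3] shift giving C1=C2 and C7–OH); the C4–C5 bond (cuprate opening of an epoxy alcohol).
2. Enabling feature: C1 bears both C7 and C2, which before ring closure are the two equivalent CH2 ends of a 2-substituted allyl unit. Sulfur on one end makes it the carbanion (C2); the [2,3] shift then hands oxygen to the other end (C7) and fixes the double bond at C1=C2.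
3. C4 is stereogenic in the ring only through the side on which that double bond lies, so closing C2–C3 from the CH2OTs arm carries the acyclic configuration into the ring with no facial selectivity needed.
4. Forward order: the acyclic chain C3–C4–C(OH)Me–allyl is built first (steps 3–5, with the C5 sulfide unit from steps 1–2), the only ring is closed in step 9, the side chain is joined in step 11, and acetylation comes last.
5. Stereochemistry: Sharpless epoxidation (L-(+)-tartrate) of an E-allylic alcohol sets C4 (after SN2 inversion) and the ring-bound carbinol; a palladium-catalysed dynamic kinetic asymmetric opening of racemic isoprene monoepoxide sets the remote carbinol; metathesis sets the E-alkene.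

Key step: step 9

Assumption: in step 10 the (1S,2S)-configured diphosphine is taken to deliver the (R)-diol; if its sense of induction is the opposite, the (1R,2R)-ligand is used instead.

**Step 1**
Reactants: 1 3-methylbut-3-en-1-ol
Product: 3 allyl sulfide alcohol 3-[(phenylsulfanyl)methyl]but-3-en-1-ol, via dilithio dianion 2 (not isolated)
Conditions: n-BuLi (2.2 equiv), TMEDA, Et2O/hexane, 0 to 25 °C; then PhSSPh, THF, −78 °C; aq NH4Cl
Reagents that add atoms: diphenyl disulfide, c1ccc(cc1)SSc1ccccc1
Why: alkoxide-directed allylic lithiation of the methyl group gives a 2-substituted allyl dianion whose two CH2 ends are equivalent, so sulfenylation by the disulfide can lead to only one constitution.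

**Step 2**
Reactants: 3 3-[(phenylsulfanyl)methyl]but-3-en-1-ol
Product: 4 4-bromo-2-[(phenylsulfanyl)methyl]but-1-ene
Conditions: CBr4, PPh3, CH2Cl2, 0 °C
Reagents that add atoms: tetrabromomethane, BrC(Br)(Br)Br
Why: Appel bromination of the primary alcohol under neutral conditions should leave the allyl sulfide and the alkene untouched.

**Step 3**
Reactants: 5 pent-1-en-4-yne
Product: 7 (2E)-3-methylhexa-2,5-dien-1-ol, via alkenylalane 6 (not isolated)
Conditions: AlMe3, Cp2ZrCl2 (cat.), CH2Cl2, 25 °C; then n-BuLi, (CH2O)n, THF, −30 to 25 °C; aq HCl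
Reagents that add atoms: trimethylaluminium, C[Al](C)C; paraformaldehyde (as formaldehyde), C=O
Why: Negishi carboalumination adds CH3 and Al syn across the terminal alkyne (Al at the terminus) and the derived ate complex is hydroxymethylated with retention, which should give the E-trisubstituted allylic alcohol while the isolated terminal alkene stays inert.

**Step 4**
Reactants: 7 (2E)-3-methylhexa-2,5-dien-1-ol
Product: 8 [(2S,3S)-3-methyl-3-(prop-2-en-1-yl)oxiran-2-yl]methanol
Conditions: Ti(OiPr)4 (5 mol%), L-(+)-diethyl tartrate (6 mol%), t-BuOOH, 4 Å MS, CH2Cl2, −20 °C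
Reagents that add atoms: tert-butyl hydroperoxide, CC(C)(C)OO
Why: Sharpless asymmetric epoxidation epoxidises only the allylic-alcohol double bond, and the L-(+)-tartrate catalyst should deliver oxygen to the face that gives the (2S,3S)-epoxide, as for other E-3-methylalk-2-en-1-ols.

**Step 5**
Reactants: 4 4-bromo-2-[(phenylsulfanyl)methyl]but-1-ene; 8 [(2S,3S)-3-methyl-3-(prop-2-en-1-yl)oxiran-2-yl]methanol
Product: 10 (2R,3S)-3-methyl-2-{3-[(phenylsulfanyl)methyl]but-3-en-1-yl}hex-5-ene-1,3-diol, via Grignard reagent 9 (not isolated)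
Conditions: 4 (3 equiv), Mg, THF, 25 °C; then CuI (10 mol%), 8, THF, −30 to 0 °C; aq NH4Cl
Reagents that add atoms: none
Why: copper-catalysed Grignard opening of a 2,3-epoxy alcohol occurs at C2 because C3 is fully substituted, and the SN2 inversion there sets the future ring stereocentre (R) next to the untouched (S)-carbinol.

**Step 6**
Reactants: 10 (2R,3S)-3-methyl-2-{3-[(phenylsulfanyl)methyl]but-3-en-1-yl}hex-5-ene-1,3-diol
Product: 11 (2R,3S)-3-hydroxy-3-methyl-2-{3-[(phenylsulfanyl)methyl]but-3-en-1-yl}hex-5-en-1-yl 4-methylbenzenesulfonate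
Conditions: TsCl, Et3N, DMAP (cat.), CH2Cl2, 0 °C
Reagents that add atoms: 4-methylbenzenesulfonyl chloride, Cc1ccc(cc1)S(Cl)(=O)=O
Why: sulfonylation should be selective for the primary hydroxyl over the tertiary one.

**Step 7**
Reactants: 11 the primary tosylate
Product: 12 (2R,3S)-3-methyl-2-{3-[(phenylsulfanyl)methyl]but-3-en-1-yl}-3-[(trimethylsilyl)oxy]hex-5-en-1-yl 4-methylbenzenesulfonate
Conditions: Me3SiOTf, 2,6-lutidine, CH2Cl2, −78 °C
Reagents that add atoms: trimethylsilyl trifluoromethanesulfonate, C[Si](C)(C)OS(=O)(=O)C(F)(F)F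
Why: silylation of the tertiary hydroxyl removes the alkoxide that could otherwise close an oxetane or trigger fragmentation of the 1,3-hydroxy tosylate under the base of step 9.

**Step 8**
Reactants: 12 the silyl ether tosylate sulfide
Product: 13 (2R,3S)-3-methyl-2-{3-[(phenylsulfinyl)methyl]but-3-en-1-yl}-3-[(trimethylsilyl)oxy]hex-5-en-1-yl 4-methylbenzenesulfonate (both sulfur epimers)
Conditions: mCPBA (1.0 equiv), NaHCO3, CH2Cl2, −78 °C
Reagents that add atoms: 3-chloroperoxybenzoic acid, OOC(=O)c1cccc(Cl)c1
Why: sulfide-to-sulfoxide oxidation is much faster than epoxidation of the two unactivated alkenes at −78 °C, and the [2,3] shift of this allyl sulfoxide is degenerate because both CH2 ends sit on the same carbon.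

**Step 9**
Reactants: 13 the allyl sulfoxide tosylate (both sulfur epimers)
Product: 18 (2S)-2-[(1R)-4-(hydroxymethyl)cyclohex-3-en-1-yl]pent-4-en-2-ol, via lithiated sulfoxide 14 (not isolated), via cyclic allyl sulfoxide 15 (not isolated), via sulfenate ester 16 (not isolated), via silyl ether alcohol 17 (not isolated)
Conditions: LiN(iPr)2 (1.1 equiv), THF, −78 to −20 °C; then Et2NH, MeOH, 25 °C; then 1 M HCl, 0 °C
Reagents that add atoms: none
Why: Deprotonation next to sulfur gives the sulfinyl-stabilised allyl lithium 14, whose α-carbon (C2) displaces the tosylate on C3 to give 15; this undergoes the [2,3]-sigmatropic sulfoxide–sulfenate (Mislow–Evans) rearrangement to 16, which diethylamine cleaves at sulfur, and dilute acid then removes the silyl group. The closest known reaction type is α-alkylation of lithiated allyl aryl sulfoxides with primary halides or sulfonates followed by thiophile-driven sulfenate cleavage (a β-hydroxymethyl vinyl anion equivalent), here run intramolecularly. The six-membered ring closes in the 6-exo-tet mode. No stereocentre is created in the product: the sulfur epimers of 13 and both epimers at the sulfinyl carbon of 15 converge because both centres are erased, and the C4 configuration is carried over since the double bond can only form between C1 and the carbon that bore sulfur. The step needs α- over γ-alkylation of the ambident anion (γ-attack would also close a six-membered ring but leave a vinyl sulfoxide); this should be secured by lithium being held at the α-carbon through chelation to the sulfinyl oxygen and by the hard sulfonate electrophile. The silyl ether keeps the tertiary oxygen from competing for the tosylate.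

**Step 10**
Reactants: 19 2-methyl-2-vinyloxirane (racemic)
Product: 21 (2R)-2-methylbut-3-ene-1,2-diol, via hydrogencarbonate monoester 20 (not isolated)
Conditions: Pd2(dba)3·CHCl3 (1 mol%), (1S,2S)-N,N′-bis[2-(diphenylphosphanyl)benzoyl]cyclohexane-1,2-diamine (3 mol%), Et3B (1 mol%), NaHCO3, CH2Cl2/H2O, 25 °C
Reagents that add atoms: sodium hydrogencarbonate, [Na+].OC([O-])=O
Why: in this dynamic kinetic asymmetric allylic substitution, zerovalent palladium ionises both epoxide enantiomers to π-allyl complexes that interconvert faster than they are attacked; the borane ties hydrogencarbonate to the alkoxide and delivers it to the tertiary terminus under ligand control, and the monoester then loses carbon dioxide.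

**Step 11**
Reactants: 18 (2S)-2-[(1R)-4-(hydroxymethyl)cyclohex-3-en-1-yl]pent-4-en-2-ol; 21 (2R)-2-methylbut-3-ene-1,2-diol (3 equiv)
Product: 22 (2R,3E,6S)-6-[(1R)-4-(hydroxymethyl)cyclohex-3-en-1-yl]-2-methylhept-3-ene-1,2,6-triol
Conditions: second-generation Grubbs catalyst RuCl2(H2IMes)(PCy3)(=CHPh) (5 mol%), CH2Cl2, 40 °C
Reagents that add atoms: none
Why: olefin cross-metathesis between the terminal alkene and the slowly homodimerising tertiary allylic alcohol should give the E-alkene because of the fully substituted allylic carbon, while the trisubstituted ring alkene stays inert.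

**Step 12**
Reactants: 22 the tetraol
Product: 23 [(4R)-4-[(2S,4E,6R)-7-(acetyloxy)-2,6-dihydroxy-6-methylhept-4-en-2-yl]cyclohex-1-en-1-yl]methyl acetate (target)
Conditions: Ac2O, pyridine, DMAP (cat.), CH2Cl2, 0 °C
Reagents that add atoms: acetic anhydride, CC(=O)OC(C)=O
Why: acylation should take both primary hydroxyls and leave the two tertiary hydroxyls free.

**Compound list**
1 | 3-methylbut-3-en-1-ol | CC(=C)CCO | starting material
2 | dilithio dianion of 1 (O-lithio, allylic C-lithio) | [Li]CC(=C)CCO[Li] | intermediate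
3 | 3-[(phenylsulfanyl)methyl]but-3-en-1-ol | OCCC(=C)CSc1ccccc1 | intermediate
4 | 4-bromo-2-[(phenylsulfanyl)methyl]but-1-ene | BrCCC(=C)CSc1ccccc1 | intermediate
5 | pent-1-en-4-yne | C=CCC#C | starting material
6 | dimethyl[(1E)-2-methylpenta-1,4-dien-1-yl]alumane | C[Al](C)/C=C(\C)CC=C | intermediate
7 | (2E)-3-methylhexa-2,5-dien-1-ol | OC/C=C(\C)CC=C | intermediate
8 | [(2S,3S)-3-methyl-3-(prop-2-en-1-yl)oxiran-2-yl]methanol | OC[C@@H]1O[C@@]1(C)CC=C | intermediate
9 | bromo{3-[(phenylsulfanyl)methyl]but-3-en-1-yl}magnesium | Br[Mg]CCC(=C)CSc1ccccc1 | intermediate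
10 | (2R,3S)-3-methyl-2-{3-[(phenylsulfanyl)methyl]but-3-en-1-yl}hex-5-ene-1,3-diol | OC[C@@H](CCC(=C)CSc1ccccc1)[C@@](C)(O)CC=C | intermediate
11 | (2R,3S)-3-hydroxy-3-methyl-2-{3-[(phenylsulfanyl)methyl]but-3-en-1-yl}hex-5-en-1-yl 4-methylbenzenesulfonate | Cc1ccc(cc1)S(=O)(=O)OC[C@@H](CCC(=C)CSc1ccccc1)[C@@](C)(O)CC=C | intermediate
12 | (2R,3S)-3-methyl-2-{3-[(phenylsulfanyl)methyl]but-3-en-1-yl}-3-[(trimethylsilyl)oxy]hex-5-en-1-yl 4-methylbenzenesulfonate | Cc1ccc(cc1)S(=O)(=O)OC[C@@H](CCC(=C)CSc1ccccc1)[C@@](C)(O[Si](C)(C)C)CC=C | intermediate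
13 | (2R,3S)-3-methyl-2-{3-[(phenylsulfinyl)methyl]but-3-en-1-yl}-3-[(trimethylsilyl)oxy]hex-5-en-1-yl 4-methylbenzenesulfonate (both sulfur epimers) | Cc1ccc(cc1)S(=O)(=O)OC[C@@H](CCC(=C)CS(=O)c1ccccc1)[C@@](C)(O[Si](C)(C)C)CC=C | intermediate
14 | α-lithio derivative of 13 (lithium on the sulfinyl-bearing carbon) | Cc1ccc(cc1)S(=O)(=O)OC[C@@H](CCC(=C)C([Li])S(=O)c1ccccc1)[C@@](C)(O[Si](C)(C)C)CC=C | intermediate
15 | trimethyl{[(2S)-2-[(1R)-4-methylidene-3-(phenylsulfinyl)cyclohexyl]pent-4-en-2-yl]oxy}silane (all epimers at the sulfinyl carbon and at sulfur) | C=C1CC[C@H](CC1S(=O)c1ccccc1)[C@@](C)(O[Si](C)(C)C)CC=C | intermediate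
16 | [(4R)-4-{(2S)-2-[(trimethylsilyl)oxy]pent-4-en-2-yl}cyclohex-1-en-1-yl]methyl benzenesulfenate | c1ccc(cc1)SOCC1=CC[C@H]([C@@](C)(O[Si](C)(C)C)CC=C)CC1 | intermediate
17 | [(4R)-4-{(2S)-2-[(trimethylsilyl)oxy]pent-4-en-2-yl}cyclohex-1-en-1-yl]methanol | OCC1=CC[C@H]([C@@](C)(O[Si](C)(C)C)CC=C)CC1 | intermediate
18 | (2S)-2-[(1R)-4-(hydroxymethyl)cyclohex-3-en-1-yl]pent-4-en-2-ol | OCC1=CC[C@H]([C@@](C)(O)CC=C)CC1 | intermediate
19 | 2-methyl-2-vinyloxirane (racemic) | CC1(CO1)C=C | starting material
20 | (2R)-1-hydroxy-2-methylbut-3-en-2-yl hydrogen carbonate | C=C[C@@](C)(OC(O)=O)CO | intermediate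
21 | (2R)-2-methylbut-3-ene-1,2-diol | C=C[C@@](C)(O)CO | intermediate
22 | (2R,3E,6S)-6-[(1R)-4-(hydroxymethyl)cyclohex-3-en-1-yl]-2-methylhept-3-ene-1,2,6-triol | OCC1=CC[C@H]([C@@](C)(O)C/C=C/[C@@](C)(O)CO)CC1 | intermediate
23 | [(4R)-4-[(2S,4E,6R)-7-(acetyloxy)-2,6-dihydroxy-6-methylhept-4-en-2-yl]cyclohex-1-en-1-yl]methyl acetate | CC(=O)OCC1=CC[C@H]([C@@](C)(O)C/C=C/[C@@](C)(O)COC(C)=O)CC1 | target

**Step count**
Total: 12 steps. Longest linear sequence: 9 steps (steps 3, 4, 5, 6, 7, 8, 9, 11, 12).

**Steps most likely to fail**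

Step 9. The ambident allyl anion may alkylate through its γ-carbon, or the lithiated sulfoxide may decay before the slow substitution at the β-branched tosylate. The fallback sets out from 12 and changes the carbanion to a sulfone, which alkylates only at the α-carbon and tolerates warming. Oxidation of 12 with mCPBA (2.2 equiv, 0 °C) would give the allyl sulfone (2R,3S)-3-methyl-2-{3-[(phenylsulfonyl)methyl]but-3-en-1-yl}-3-[(trimethylsilyl)oxy]hex-5-en-1-yl 4-methylbenzenesulfonate F1. Treatment with LiN(iPr)2 in THF (−78 to 0 °C) should close the ring to the cyclic allyl sulfone trimethyl{[(2S)-2-[(1R)-4-methylidene-3-(phenylsulfonyl)cyclohexyl]pent-4-en-2-yl]oxy}silane F2. A Pd(PPh3)4-catalysed 1,3-sulfonyl shift would move sulfur to the exocyclic carbon and the double bond into the ring at C1=C2, giving trimethyl{[(2S)-2-[(1R)-4-[(phenylsulfonyl)methyl]cyclohex-3-en-1-yl]pent-4-en-2-yl]oxy}silane F3. Deprotonation with n-BuLi and oxidative desulfonylation with MoO5·pyridine·HMPA would give the enal (4R)-4-{(2S)-2-[(trimethylsilyl)oxy]pent-4-en-2-yl}cyclohex-1-ene-1-carbaldehyde F4. Luche reduction (NaBH4, CeCl3·7H2O, MeOH) comes back to the route at 17, which is hydrolysed to 18 as in step 9.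

Step 5. Attack at the epoxide carbon next to the fully substituted centre may be slow enough for Payne rearrangement or halohydrin formation by the magnesium halide to intervene. The fallback sets out from 8 and activates that carbon as the α-position of an ester. Oxidation with TEMPO/NaOCl/NaClO2 would give (2R,3S)-3-methyl-3-(prop-2-en-1-yl)oxirane-2-carboxylic acid F5, and Me3SiCHN2 in MeOH its ester methyl (2R,3S)-3-methyl-3-(prop-2-en-1-yl)oxirane-2-carboxylate F6. The magnesium cuprate made from 9 and CuBr·SMe2 (THF, −40 °C) should open the glycidic ester at the α-carbon with the same inversion, giving methyl (2S,3S)-3-hydroxy-3-methyl-2-{3-[(phenylsulfanyl)methyl]but-3-en-1-yl}hex-5-enoate F7. Reduction with LiAlH4 comes back to the route at 10.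

Step 1. Proton transfer from the first-formed allyl sulfide to unreacted dianion may lead to double sulfenylation. The fallback sets out from 1 and separates carbon–silicon from carbon–sulfur bond formation. The same dianion is quenched with Me3SiCl and worked up with dilute acid to give the allylsilane 3-[(trimethylsilyl)methyl]but-3-en-1-ol F8, which has no acidic position. Electrophilic SE2′ sulfenylation with PhSCl (CH2Cl2, −78 °C) comes back to the route at 3; the allyl transposition is without consequence because both CH2 ends are equivalent.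

**Further compounds**
F1 | step 9 | (2R,3S)-3-methyl-2-{3-[(phenylsulfonyl)methyl]but-3-en-1-yl}-3-[(trimethylsilyl)oxy]hex-5-en-1-yl 4-methylbenzenesulfonate | Cc1ccc(cc1)S(=O)(=O)OC[C@@H](CCC(=C)CS(=O)(=O)c1ccccc1)[C@@](C)(O[Si](C)(C)C)CC=C
F2 | step 9 | trimethyl{[(2S)-2-[(1R)-4-methylidene-3-(phenylsulfonyl)cyclohexyl]pent-4-en-2-yl]oxy}silane (both epimers at the sulfonyl carbon) | C=C1CC[C@H](CC1S(=O)(=O)c1ccccc1)[C@@](C)(O[Si](C)(C)C)CC=C
F3 | step 9 | trimethyl{[(2S)-2-[(1R)-4-[(phenylsulfonyl)methyl]cyclohex-3-en-1-yl]pent-4-en-2-yl]oxy}silane | O=S(=O)(CC1=CC[C@H]([C@@](C)(O[Si](C)(C)C)CC=C)CC1)c1ccccc1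
F4 | step 9 | (4R)-4-{(2S)-2-[(trimethylsilyl)oxy]pent-4-en-2-yl}cyclohex-1-ene-1-carbaldehyde | O=CC1=CC[C@H]([C@@](C)(O[Si](C)(C)C)CC=C)CC1
F5 | step 5 | (2R,3S)-3-methyl-3-(prop-2-en-1-yl)oxirane-2-carboxylic acid | OC(=O)[C@@H]1O[C@@]1(C)CC=C
F6 | step 5 | methyl (2R,3S)-3-methyl-3-(prop-2-en-1-yl)oxirane-2-carboxylate | COC(=O)[C@@H]1O[C@@]1(C)CC=C
F7 | step 5 | methyl (2S,3S)-3-hydroxy-3-methyl-2-{3-[(phenylsulfanyl)methyl]but-3-en-1-yl}hex-5-enoate | COC(=O)[C@@H](CCC(=C)CSc1ccccc1)[C@@](C)(O)CC=C
F8 | step 1 | 3-[(trimethylsilyl)methyl]but-3-en-1-ol | C[Si](C)(C)CC(=C)CCO
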